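**Strategy.** Everything rests on disconnecting C4–C5 and C9–C10, which unravels the decalin to an acyclic epoxy-polyene built from (S)-citronellol (C9, C11–C16), a homogeranyl unit and CBr4 (C8). In one operation a Lewis acid opens the (3S,4S)-epoxide at C4, ring A closes, and the C10 cation is captured by C9 of a Z-allylsilane, so ring B (C5–C10) closes last and silicon leaves the C8=C17 methylene. The step exploits the trans A/B fusion (H5 anti to the C10 methyl), the equatorial C18 on quaternary C4 and the methylene beside C9. The C3–O bond, absent from the target, relays absolute configuration and is later removed by radical deoxygenation.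

Key step: step 11

Remark: the target is taken exactly as drawn, a labd-8(17)-ene whose carboxyl (C18) is equatorial on C4 and trans to the C10 methyl (4R,5R,9S,10R,13S); atom labels follow labdane numbering (ring A = C1–C5 and C10, ring B = C5–C10, C17 = methylene carbon, C19 and C20 = methyls on C4 and C10), and metal alkoxide forms of numbered alcohols are not numbered separately.

Step 1
Reactants: 1 (S)-citronellol
Product: 2 (S)-citronellyl acetate
Conditions: Ac2O, pyridine, DMAP (cat.), CH2Cl2, 23 °C
Reagents that add atoms: acetic anhydride, CC(=O)OC(C)=O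
Why: DMAP-catalysed acylation of the primary alcohol installs the acetate of the target, which is carried to the end; C13 is untouched.

Step 2
Reactants: 2 (S)-citronellyl acetate
Product: 3 (3S)-3-methyl-6-oxohexyl acetate
Conditions: O3, CH2Cl2, −78 °C; then PPh3, −78 → 23 °C
Reagents that add atoms: ozone, [O-][O+]=O
Why: Ozonolysis with reductive work-up cleaves the only alkene to the aldehyde whose carbon becomes C9; the acetate and C13 are inert.

Step 3
Reactants: 3 (3S)-3-methyl-6-oxohexyl acetate
Product: 4 (3S)-7,7-dibromo-3-methylhept-6-en-1-yl acetate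
Conditions: CBr4, PPh3, CH2Cl2, 0 °C
Reagents that add atoms: carbon tetrabromide, BrC(Br)(Br)Br
Why: Ramirez dibromo-olefination (first stage of the Corey–Fuchs sequence) converts the aldehyde into the 1,1-dibromoalkene whose new carbon is C8; the neutral conditions spare the acetate.

Step 4
Reactants: 5 5-bromo-2-methylpent-2-ene
Product: 6 6-methylhept-5-en-1-yne
Conditions: LiC≡CH·H2NCH2CH2NH2, DMSO, 23 °C
Reagents that add atoms: lithium acetylide (ethylenediamine complex), [Li]C#C
Why: SN2 alkylation of lithium acetylide by a primary homoallylic bromide gives the terminal alkyne (future C5 and C10).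

Step 5
Reactants: 6 6-methylhept-5-en-1-yne
Product: 9 (3E)-4,8-dimethylnona-3,7-dien-1-ol (homogeraniol), via alkenyldimethylalane 7 (not isolated), via lithium alkenylalanate 8 (not isolated)
Conditions: Me3Al, Cp2ZrCl2 (cat.), CH2Cl2, 23 °C; then n-BuLi, THF, −78 → 0 °C; oxirane, 0 → 23 °C; then 1 M HCl
Reagents that add atoms: trimethylaluminium, C[Al](C)C; oxirane, C1CO1
Why: Negishi zirconium-catalysed methylalumination adds methyl (C20) and aluminium syn across the alkyne, and the derived alanate opens oxirane with retention at the alkenyl carbon, so the C5=C10 alkene is formed E.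

Step 6
Reactants: 9 homogeraniol
Product: 10 (3E)-1-iodo-4,8-dimethylnona-3,7-diene (homogeranyl iodide)
Conditions: I2, PPh3, imidazole, CH2Cl2, 0 °C
Reagents that add atoms: iodine, II
Why: Appel-type (Garegg–Samuelsson) iodination of the primary alcohol proceeds by SN2 and leaves both alkenes untouched.

Step 7
Reactants: 10 homogeranyl iodide; 4 (3S)-7,7-dibromo-3-methylhept-6-en-1-yl acetate
Product: 12 (3S,6Z,10E)-7-bromo-3,11,15-trimethylhexadeca-6,10,14-trien-1-yl acetate, via homogeranylzinc iodide 11 (not isolated)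
Conditions: Zn dust, LiCl, THF, 40 °C; then 4, PdCl2(DPEphos) (5 mol%), THF, 0 → 23 °C
Reagents that add atoms: none
Why: Zinc insertion into the primary iodide is followed by a Negishi coupling in which oxidative addition occurs at the C–Br bond trans to the alkyl chain of the 1,1-dibromoalkene, so C7 enters trans to C11 and the remaining bromide is Z; alkylzinc halides tolerate the acetate.

Step 8
Reactants: 12 bromotrienyl acetate
Product: 13 (3S,6Z,10E,14E)-7-bromo-16-hydroxy-3,11,15-trimethylhexadeca-6,10,14-trien-1-yl acetate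
Conditions: SeO2 (cat.), t-BuOOH, salicylic acid (cat.), CH2Cl2, 23 °C, run to partial conversion
Reagents that add atoms: selenium dioxide, O=[Se]=O; tert-butyl hydroperoxide, CC(C)(C)OO
Why: SeO2/t-BuOOH allylic oxidation (ene reaction then 2,3-sigmatropic shift) hydroxylates the E-methyl of the terminal isopropylidene group, the least hindered trisubstituted alkene, as is known for farnesyl and geranylgeranyl esters; the bromoalkene is deactivated and the new CH2OH (C18) is trans to C2.

Step 9
Reactants: 13 bromo allylic alcohol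
Product: 14 (3S,6Z,10E,14E)-16-hydroxy-3,11,15-trimethyl-7-[(trimethylsilyl)methyl]hexadeca-6,10,14-trien-1-yl acetate
Conditions: Me3SiCH2MgCl (3 equiv), Pd(PPh3)4 (5 mol%), THF, 0 → 23 °C; aq. NH4Cl
Reagents that add atoms: (trimethylsilyl)methylmagnesium chloride, C[Si](C)(C)C[Mg]Cl
Why: Kumada–Corriu coupling of an alkenyl bromide with Me3SiCH2MgCl is the classical allylsilane synthesis and proceeds with retention, so CH2SiMe3 (C17) ends cis to C11; one equivalent is spent on the hydroxyl, and esters are known to survive this coupling at low temperature.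

Step 10
Reactants: 14 allylsilane allylic alcohol
Product: 15 (3S,6Z,10E)-13-[(2S,3S)-3-(hydroxymethyl)-3-methyloxiran-2-yl]-3,11-dimethyl-7-[(trimethylsilyl)methyl]trideca-6,10-dien-1-yl acetate
Conditions: Ti(OiPr)4 (10 mol%), L-(+)-diethyl tartrate (12 mol%), t-BuOOH, 4 Å molecular sieves, CH2Cl2, −20 °C
Reagents that add atoms: tert-butyl hydroperoxide, CC(C)(C)OO
Why: Katsuki–Sharpless asymmetric epoxidation is directed by the allylic hydroxyl, so only the C3=C4 alkene reacts, and L-(+)-tartrate delivers oxygen to the face that gives the (3S,4S)-epoxide, which later fixes the absolute configuration of all ring stereocentres.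

Step 11
Reactants: 15 epoxy alcohol
Product: 16 (13S)-3β,18-dihydroxylabd-8(17)-en-15-yl acetate
Conditions: MeAlCl2 (3 equiv), CH2Cl2, −78 °C; then aq. KNaC4H4O6
Reagents that add atoms: none
Why: MeAlCl2 turns the hydroxyl into an aluminium alkoxide that chelates and activates the oxirane; C5 of the E C5=C10 alkene attacks the tertiary carbon C4 with inversion (6-endo opening of the epoxide, 6-endo-trig at the alkene, ring A), the developing C10 cation is captured by C9 of the allylsilane (6-endo-trig, ring B), and loss of Me3Si from the β-silyl cation at C8 leaves the C8=C17 methylene. The closest known reaction type is the epoxide-initiated, allylsilane-terminated cation–olefin polycyclization, including variants with hydroxymethyl-substituted oxiranes. C4 is set by anti opening of the E-derived epoxide, which places C18 (trans to C2) equatorial and C19 axial, while C3 keeps its oxygen as the equatorial 3β-hydroxyl. C5 and C10 follow from anti addition across the E alkene in a chair–chair transition state (trans fusion, C20 axial), C9 follows from the Z allylsilane geometry, which puts C11 equatorial, and the absolute sense comes from the epoxide. The step needs opening at C4 and not at C3, secured by the tertiary carbon and the six-membered transition state, and initiation only at the epoxide, secured by an oxophilic Lewis acid at −78 °C that leaves the allylsilane and the ester alone. The position of the new alkene is secured by silicon.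

Step 12
Reactants: 16 diol
Product: 17 (13S)-3β,18-(thiocarbonyldioxy)labd-8(17)-en-15-yl acetate (cyclic thionocarbonate)
Conditions: 1,1'-thiocarbonyldiimidazole, DMAP (cat.), toluene, 80 °C
Reagents that add atoms: 1,1'-thiocarbonyldiimidazole, S=C(n1ccnc1)n1ccnc1
Why: The diequatorial 1,3-diol closes to the six-membered cyclic thionocarbonate by double acyl transfer; the acetate and the alkene are unaffected.

Step 13
Reactants: 17 cyclic thionocarbonate
Product: 19 (13S)-18-hydroxylabd-8(17)-en-15-yl acetate, via stannyl thiocarbonate 18 (not isolated)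
Conditions: Bu3SnH (slow addition), AIBN (cat.), toluene, 110 °C; then H2O, SiO2
Reagents that add atoms: none
Why: In this Barton-type radical deoxygenation the stannyl radical adds to sulfur and the adduct fragments towards the more stable secondary C3 radical rather than the primary C18 radical, hydrogen transfer gives C3H2, and the thiocarbonate left on C18 loses COS on hydrolysis.

Step 14
Reactants: 19 primary alcohol
Product: 21 (13S)-15-acetoxylabd-8(17)-en-18-oic acid (target), via aldehyde 20 (not isolated)
Conditions: CrO3, H2SO4, H2O, acetone, 0 °C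
Reagents that add atoms: water, O
Why: Jones oxidation takes the neopentyl primary alcohol through the aldehyde hydrate to the acid, as is routine for C18/C19 alcohols of diterpenes bearing an exocyclic methylene; acetate and alkene should survive the short exposure at 0 °C.

**Compound list**

1 | (S)-citronellol, (3S)-3,7-dimethyloct-6-en-1-ol | CC(C)=CCC[C@H](C)CCO | starting material
2 | (S)-citronellyl acetate | CC(C)=CCC[C@H](C)CCOC(C)=O | intermediate
3 | (3S)-3-methyl-6-oxohexyl acetate | O=CCC[C@H](C)CCOC(C)=O | intermediate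
4 | (3S)-7,7-dibromo-3-methylhept-6-en-1-yl acetate | BrC(Br)=CCC[C@H](C)CCOC(C)=O | intermediate
5 | 5-bromo-2-methylpent-2-ene | CC(C)=CCCBr | starting material
6 | 6-methylhept-5-en-1-yne | C#CCCC=C(C)C | intermediate
7 | dimethyl[(1E)-2,6-dimethylhepta-1,5-dien-1-yl]alane | C[Al](C)/C=C(C)/CCC=C(C)C | intermediate
8 | lithium butyl[(1E)-2,6-dimethylhepta-1,5-dien-1-yl]dimethylaluminate | [Li+].CCCC[Al-](C)(C)/C=C(C)/CCC=C(C)C | intermediate
9 | (3E)-4,8-dimethylnona-3,7-dien-1-ol (homogeraniol) | OCC/C=C(C)/CCC=C(C)C | intermediate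
10 | (3E)-1-iodo-4,8-dimethylnona-3,7-diene (homogeranyl iodide) | ICC/C=C(C)/CCC=C(C)C | intermediate
11 | [(3E)-4,8-dimethylnona-3,7-dien-1-yl]zinc iodide | I[Zn]CC/C=C(C)/CCC=C(C)C | intermediate
12 | (3S,6Z,10E)-7-bromo-3,11,15-trimethylhexadeca-6,10,14-trien-1-yl acetate | CC(C)=CCC/C(C)=C/CC/C(Br)=C/CC[C@H](C)CCOC(C)=O | intermediate
13 | (3S,6Z,10E,14E)-7-bromo-16-hydroxy-3,11,15-trimethylhexadeca-6,10,14-trien-1-yl acetate | OC/C(C)=C/CC/C(C)=C/CC/C(Br)=C/CC[C@H](C)CCOC(C)=O | intermediate
14 | (3S,6Z,10E,14E)-16-hydroxy-3,11,15-trimethyl-7-[(trimethylsilyl)methyl]hexadeca-6,10,14-trien-1-yl acetate | OC/C(C)=C/CC/C(C)=C/CC/C(C[Si](C)(C)C)=C/CC[C@H](C)CCOC(C)=O | intermediate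
15 | (3S,6Z,10E)-13-[(2S,3S)-3-(hydroxymethyl)-3-methyloxiran-2-yl]-3,11-dimethyl-7-[(trimethylsilyl)methyl]trideca-6,10-dien-1-yl acetate | OC[C@]1(C)O[C@H]1CC/C(C)=C/CC/C(C[Si](C)(C)C)=C/CC[C@H](C)CCOC(C)=O | intermediate
16 | (13S)-3β,18-dihydroxylabd-8(17)-en-15-yl acetate | C=C1CC[C@@H]2[C@](C)(CC[C@H](O)[C@@]2(C)CO)[C@H]1CC[C@H](C)CCOC(C)=O | intermediate
17 | (13S)-3β,18-(thiocarbonyldioxy)labd-8(17)-en-15-yl acetate | C=C1CC[C@@H]2[C@](C)(CC[C@@H]3OC(=S)OC[C@@]23C)[C@H]1CC[C@H](C)CCOC(C)=O | intermediate
18 | (13S)-18-({[(tributylstannyl)sulfanyl]carbonyl}oxy)labd-8(17)-en-15-yl acetate | C=C1CC[C@@H]2[C@](C)(CCC[C@@]2(C)COC(=O)S[Sn](CCCC)(CCCC)CCCC)[C@H]1CC[C@H](C)CCOC(C)=O | intermediate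
19 | (13S)-18-hydroxylabd-8(17)-en-15-yl acetate | C=C1CC[C@@H]2[C@](C)(CCC[C@@]2(C)CO)[C@H]1CC[C@H](C)CCOC(C)=O | intermediate
20 | (13S)-18-oxolabd-8(17)-en-15-yl acetate | C=C1CC[C@@H]2[C@](C)(CCC[C@@]2(C)C=O)[C@H]1CC[C@H](C)CCOC(C)=O | intermediate
21 | (13S)-15-acetoxylabd-8(17)-en-18-oic acid, (1R,4aR,5S,8aR)-5-[(3S)-5-acetoxy-3-methylpentyl]-1,4a-dimethyl-6-methylidenedecahydronaphthalene-1-carboxylic acid | C=C1CC[C@@H]2[C@](C)(CCC[C@@]2(C)C(=O)O)[C@H]1CC[C@H](C)CCOC(C)=O | target

**Totals.** Total step count: 14. Longest linear sequence: 11 steps (steps 1–3 or 4–6, then 7–14).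

**Steps most likely to fail**

Step 11. The chelated epoxide, inductively deactivated by the neighbouring oxygen, may ionise sluggishly, so that hydride shift to a ketone, chloride capture at C4 or protodesilylation outruns the cascade; ring B may also close with partial loss of the trans fusion. The fallback replaces the cationic closure by a radical one. Setting out from 13, methylation in place of silylmethylation (Me2Zn, Pd(P(t-Bu)3)2, THF) should give (3S,6E,10E,14E)-16-hydroxy-3,7,11,15-tetramethylhexadeca-6,10,14-trien-1-yl acetate F1. Katsuki–Sharpless epoxidation as in step 10 should then give its (2S,3S)-epoxy alcohol F2. Cp2TiCl (trivalent titanium, from Cp2TiCl2 and Mn dust, THF, 23 °C) should open the epoxide homolytically to the C4 radical, close rings A and B by two 6-endo radical cyclizations and end by β-hydride elimination towards C17, coming back to the route at 16. In this variant the C18/C19 arrangement rests only on the chair preference of the radical.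

Step 13. Fragmentation of the six-membered thionocarbonate may be slow, so that reduction without C–O cleavage, or cleavage towards C18, competes. The fallback is a stepwise Barton–McCombie sequence. Setting out from 16, selective silylation of the primary hydroxyl (TBSCl, imidazole) should give (13S)-18-[(tert-butyldimethylsilyl)oxy]-3β-hydroxylabd-8(17)-en-15-yl acetate F3. Thiocarbonyldiimidazole should give the 3β-O-(imidazol-1-ylthiocarbonyl) derivative F4, and Bu3SnH/AIBN the 3-deoxy silyl ether F5. HF·pyridine then comes back to the route at 19.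

Step 8. Allylic oxidation may lose site selectivity (attack at C1 of the internal alkene) or over-oxidise to the enal, with low mass recovery. The fallback builds the allylic alcohol by cleavage and olefination. Setting out from 12, NBS in aqueous THF should give the terminal bromohydrin (3S,6Z,10E)-7,14-dibromo-15-hydroxy-3,11,15-trimethylhexadeca-6,10-dien-1-yl acetate F6 (C14 epimers), and DBU the terminal epoxide F7. HIO4 should cleave it to (3S,6Z,10E)-7-bromo-3,11-dimethyl-14-oxotetradeca-6,10-dien-1-yl acetate F8. Wittig reaction with Ph3P=C(CH3)CHO should give the E-enal F9, and Luche reduction (NaBH4, CeCl3·7H2O) comes back to the route at 13.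

**Further compounds**

F1 | step 11 | (3S,6E,10E,14E)-16-hydroxy-3,7,11,15-tetramethylhexadeca-6,10,14-trien-1-yl acetate | OC/C(C)=C/CC/C(C)=C/CC/C(C)=C/CC[C@H](C)CCOC(C)=O
F2 | step 11 | (3S,6E,10E)-13-[(2S,3S)-3-(hydroxymethyl)-3-methyloxiran-2-yl]-3,7,11-trimethyltrideca-6,10-dien-1-yl acetate | OC[C@]1(C)O[C@H]1CC/C(C)=C/CC/C(C)=C/CC[C@H](C)CCOC(C)=O
F3 | step 13 | (13S)-18-[(tert-butyldimethylsilyl)oxy]-3β-hydroxylabd-8(17)-en-15-yl acetate | C=C1CC[C@@H]2[C@](C)(CC[C@H](O)[C@@]2(C)CO[Si](C)(C)C(C)(C)C)[C@H]1CC[C@H](C)CCOC(C)=O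
F4 | step 13 | (13S)-18-[(tert-butyldimethylsilyl)oxy]-3β-[(1H-imidazol-1-ylcarbonothioyl)oxy]labd-8(17)-en-15-yl acetate | C=C1CC[C@@H]2[C@](C)(CC[C@H](OC(=S)n3ccnc3)[C@@]2(C)CO[Si](C)(C)C(C)(C)C)[C@H]1CC[C@H](C)CCOC(C)=O
F5 | step 13 | (13S)-18-[(tert-butyldimethylsilyl)oxy]labd-8(17)-en-15-yl acetate | C=C1CC[C@@H]2[C@](C)(CCC[C@@]2(C)CO[Si](C)(C)C(C)(C)C)[C@H]1CC[C@H](C)CCOC(C)=O
F6 | step 8 | (3S,6Z,10E)-7,14-dibromo-15-hydroxy-3,11,15-trimethylhexadeca-6,10-dien-1-yl acetate (C14 epimers) | CC(C)(O)C(Br)CC/C(C)=C/CC/C(Br)=C/CC[C@H](C)CCOC(C)=O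
F7 | step 8 | (3S,6Z,10E)-7-bromo-13-(3,3-dimethyloxiran-2-yl)-3,11-dimethyltrideca-6,10-dien-1-yl acetate (oxirane epimers) | CC1(C)OC1CC/C(C)=C/CC/C(Br)=C/CC[C@H](C)CCOC(C)=O
F8 | step 8 | (3S,6Z,10E)-7-bromo-3,11-dimethyl-14-oxotetradeca-6,10-dien-1-yl acetate | O=CCC/C(C)=C/CC/C(Br)=C/CC[C@H](C)CCOC(C)=O
F9 | step 8 | (3S,6Z,10E,14E)-7-bromo-3,11,15-trimethyl-16-oxohexadeca-6,10,14-trien-1-yl acetate | O=C/C(C)=C/CC/C(C)=C/CC/C(Br)=C/CC[C@H](C)CCOC(C)=O
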